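**Retrosynthetic overview**

1. Ring D is closed last: C15–C16 by a nickel-catalysed reductive alkyne–aldehyde cyclisation of a 15,20-dialdehyde, which installs the 15-oxygen and the 16-methylene together.
2. Ring B is closed before that: C6–C8 by an intramolecular ester-enolate SN2′ displacement of an exocyclic allylic chloride (quaternary C-8); the C-4 methyl is then added on the rigid A/B/C tricycle.
3. The two halves are joined late: a ring A acid is esterified with a ring C chlorohydrin and an Ireland–Claisen rearrangement forms C9–C10 (quaternary C-10); the C-20 carboxyl is later reduced to the aldehyde.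
4. The ring A acid comes from an organocatalytic Diels–Alder reaction and a one-carbon homologation; the ring C alcohol from Evans alkylation, ring-closing metathesis, Ohira–Bestmann alkynylation and CBS reduction.
5. Ring order: A and C separately, then B, then D.

Assumption: positions are cited in gibberellane numbering (C-1 to C-20; α is the face of the C-20 aldehyde), centres that are epimer mixtures at a given stage are left unspecified in the SMILES, and (4S)-4-benzyl-1,3-oxazolidin-2-one is used as a recoverable auxiliary reagent.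

**Route**

Step 1
Reactants: 1 methyl (2E)-but-2-enoate
Product: 2 methyl (2E)-4-oxobut-2-enoate
Conditions: SeO2, 1,4-dioxane, reflux
Reagents that add atoms: selenium dioxide O=[Se]=O
Why: Riley allylic oxidation converts the γ-methyl group of the crotonate into the aldehyde and leaves the (E)-enoate intact.

Step 2
Reactants: 3 (2E)-penta-2,4-dien-1-ol
Product: 4 tert-butyl(dimethyl)[(2E)-penta-2,4-dien-1-yloxy]silane
Conditions: t-BuMe2SiCl, imidazole, CH2Cl2, 0 °C → rt
Reagents that add atoms: tert-butyl(chloro)dimethylsilane CC(C)(C)[Si](C)(C)Cl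
Why: Standard silylation of a primary alcohol; the silyl ether masks C-20 until step 7.

Step 3
Reactants: 2 methyl (2E)-4-oxobut-2-enoate; 4 tert-butyl(dimethyl)[(2E)-penta-2,4-dien-1-yloxy]silane
Product: 5 methyl (1S,2S,3S)-3-({[tert-butyl(dimethyl)silyl]oxy}methyl)-2-formylcyclohex-4-ene-1-carboxylate
Conditions: (5S)-5-benzyl-2,2,3-trimethylimidazolidin-4-one·HCl (20 mol %), MeCN/H2O 95:5, −10 °C
Reagents that add atoms: none
Why: Iminium-catalysed (MacMillan) Diels–Alder reaction: the benzyl group shields one face of the (E)-iminium ion so the diene adds to the other and sets the future C-5 (S at the formyl carbon, as for cinnamaldehyde with this catalyst), the unsubstituted diene terminus bonds to the iminium β-carbon, and the endo mode puts CH2OSi cis to CHO.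

Step 4
Reactants: 5 methyl (1S,2S,3S)-3-({[tert-butyl(dimethyl)silyl]oxy}methyl)-2-formylcyclohex-4-ene-1-carboxylate
Product: 6 methyl (1S,2R,3S)-3-({[tert-butyl(dimethyl)silyl]oxy}methyl)-2-(2-methoxyethenyl)cyclohex-4-ene-1-carboxylate (E/Z mixture)
Conditions: Ph3P(CH2OMe)Cl, KN(SiMe3)2, THF, −78 → 0 °C
Reagents that add atoms: (methoxymethyl)triphenylphosphonium chloride COC[P+](c1ccccc1)(c1ccccc1)c1ccccc1.[Cl-]
Why: Wittig methoxymethylenation adds the future C-7; the ylide at low temperature should not epimerise the α-stereocentre (C-5).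

Step 5
Reactants: 6 methyl (1S,2R,3S)-3-({[tert-butyl(dimethyl)silyl]oxy}methyl)-2-(2-methoxyethenyl)cyclohex-4-ene-1-carboxylate
Product: 7 methyl (1S,2S,3S)-3-({[tert-butyl(dimethyl)silyl]oxy}methyl)-2-(2-methoxy-2-oxoethyl)cyclohex-4-ene-1-carboxylate
Conditions: C5H5NH[CrO3Cl] (pyridinium chlorochromate), CH2Cl2, rt
Reagents that add atoms: pyridinium chlorochromate [O-][Cr](=O)(=O)Cl.c1cc[nH+]cc1
Why: Chlorochromate oxidation of an enol ether gives the ester directly (attack at the oxygen-bearing carbon with hydride shift), so C-7 arrives as its methyl ester and no stereocentre is touched.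

Step 6
Reactants: 7 methyl (1S,2S,3S)-3-({[tert-butyl(dimethyl)silyl]oxy}methyl)-2-(2-methoxy-2-oxoethyl)cyclohex-4-ene-1-carboxylate
Product: 8 methyl (1S,2S,3S)-3-({[tert-butyl(dimethyl)silyl]oxy}methyl)-2-(2-methoxy-2-oxoethyl)cyclohexane-1-carboxylate
Conditions: H2 (1 atm), Pd/C (10 %), EtOAc, rt
Reagents that add atoms: none
Why: Heterogeneous hydrogenation of the only alkene (C1=C2) in a neutral solvent that leaves the silyl ether intact.

Step 7
Reactants: 8 methyl (1S,2S,3S)-3-({[tert-butyl(dimethyl)silyl]oxy}methyl)-2-(2-methoxy-2-oxoethyl)cyclohexane-1-carboxylate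
Product: 11 (1S,2S,3S)-2-(2-methoxy-2-oxoethyl)-3-(methoxycarbonyl)cyclohexane-1-carboxylic acid, via primary alcohol 9 (not isolated), via aldehyde 10 (not isolated)
Conditions: CrO3, H2SO4, acetone/H2O, 0 °C → rt
Reagents that add atoms: water O
Why: Jones oxidation: the acidic medium removes the silyl group and hexavalent chromium takes the alcohol through the aldehyde hydrate to the acid faster than the hydroxy esters lactonise; C-10 and C-4 stay epimerisable and are reset in steps 17 and 19.

Step 8
Reactants: 12 methyl 2-(hydroxymethyl)prop-2-enoate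
Product: 13 methyl 2-(bromomethyl)prop-2-enoate
Conditions: PBr3, Et2O, −10 °C → rt
Reagents that add atoms: phosphorus tribromide BrP(Br)Br
Why: Bromination of a primary allylic alcohol through its phosphite ester (SN2 and SN2′ give the same product here).

Step 9
Reactants: 14 hex-5-enoyl chloride
Product: 15 (4S)-4-benzyl-3-(hex-5-enoyl)-1,3-oxazolidin-2-one
Conditions: (4S)-4-benzyl-1,3-oxazolidin-2-one, n-BuLi, THF, −78 °C; then 14
Reagents that add atoms: (4S)-4-benzyl-1,3-oxazolidin-2-one O=C1OC[C@H](Cc2ccccc2)N1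
Why: N-Acylation of the lithiated Evans auxiliary.

Step 10
Reactants: 15 (4S)-4-benzyl-3-(hex-5-enoyl)-1,3-oxazolidin-2-one; 13 methyl 2-(bromomethyl)prop-2-enoate
Product: 16 (4S)-4-benzyl-3-{(2R)-2-[2-(methoxycarbonyl)prop-2-en-1-yl]hex-5-enoyl}-1,3-oxazolidin-2-one
Conditions: NaN(SiMe3)2, THF, −78 °C; then 13, −78 → −40 °C
Reagents that add atoms: none
Why: Evans asymmetric alkylation: the chelated (Z)-enolate is attacked on the face away from the benzyl group, giving the (2R) centre (future C-13) as in the known allylation of the propionyl analogue.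

Step 11
Reactants: 16 (4S)-4-benzyl-3-{(2R)-2-[2-(methoxycarbonyl)prop-2-en-1-yl]hex-5-enoyl}-1,3-oxazolidin-2-one
Product: 17 (4S)-4-benzyl-3-{[(1R)-3-(methoxycarbonyl)cyclohex-3-en-1-yl]carbonyl}-1,3-oxazolidin-2-one
Conditions: second-generation Grubbs catalyst RuCl2(=CHPh)(H2IMes)(PCy3) (3 mol %), CH2Cl2, 40 °C
Reagents that add atoms: none
Why: Ring-closing metathesis between the terminal alkene and the acrylate-type alkene closes ring C as a cyclohexene-1-carboxylate (C8=C9) with loss of ethene.

Step 12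
Reactants: 17 (4S)-4-benzyl-3-{[(1R)-3-(methoxycarbonyl)cyclohex-3-en-1-yl]carbonyl}-1,3-oxazolidin-2-one
Product: 18 methyl (5R)-5-(hydroxymethyl)cyclohex-1-ene-1-carboxylate
Conditions: LiBH4, MeOH (1 equiv), Et2O, 0 °C
Reagents that add atoms: none
Why: Reductive removal of the auxiliary: the imide carbonyl is much more electrophilic than the conjugated methyl ester, so borohydride reduces it selectively and the auxiliary is recovered.

Step 13
Reactants: 18 methyl (5R)-5-(hydroxymethyl)cyclohex-1-ene-1-carboxylate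
Product: 20 methyl (5R)-5-ethynylcyclohex-1-ene-1-carboxylate, via aldehyde 19 (not isolated)
Conditions: Dess–Martin periodinane, NaHCO3, CH2Cl2, rt; then MeC(O)C(N2)P(O)(OMe)2, K2CO3, MeOH, 0 °C → rt
Reagents that add atoms: dimethyl (1-diazo-2-oxopropyl)phosphonate CC(=O)C(=[N+]=[N-])P(=O)(OC)OC
Why: Dess–Martin oxidation and Ohira–Bestmann (Seyferth–Gilbert) homologation turn CH2OH into the C16≡C17 alkyne; the mild carbonate conditions at 0 °C keep the α-stereocentre.

Step 14
Reactants: 20 methyl (5R)-5-ethynylcyclohex-1-ene-1-carboxylate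
Product: 21 2-chloro-1-[(5R)-5-ethynylcyclohex-1-en-1-yl]ethan-1-one
Conditions: ICH2Cl, MeLi·LiBr (3 equiv each), THF/Et2O, −78 °C; aq. NH4Cl
Reagents that add atoms: chloroiodomethane ClCI
Why: Chloromethyllithium adds 1,2 to the ester and the tetrahedral alkoxide survives at −78 °C, collapsing to the α′-chloro enone only on work-up (the first equivalent of MeLi is consumed by the alkyne C–H).

Step 15
Reactants: 21 2-chloro-1-[(5R)-5-ethynylcyclohex-1-en-1-yl]ethan-1-one
Product: 22 (1R)-2-chloro-1-[(5R)-5-ethynylcyclohex-1-en-1-yl]ethan-1-ol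
Conditions: (R)-2-butyl-CBS-oxazaborolidine (15 mol %), catecholborane, toluene, −78 °C
Reagents that add atoms: none
Why: Corey–Bakshi–Shibata reduction with the alkenyl group as the large substituent: the (R)-catalyst gives the (R)-chlorohydrin (mirror of the (S)-catalyst/2-chloroacetophenone case), and catecholborane at −78 °C does not hydroborate the alkyne.

Step 16
Reactants: 11 (1S,2S,3S)-2-(2-methoxy-2-oxoethyl)-3-(methoxycarbonyl)cyclohexane-1-carboxylic acid; 22 (1R)-2-chloro-1-[(5R)-5-ethynylcyclohex-1-en-1-yl]ethan-1-ol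
Product: 24 (1R)-2-chloro-1-[(5R)-5-ethynylcyclohex-1-en-1-yl]ethyl (1S,2R,3S)-2-(2-methoxy-2-oxoethyl)-3-(methoxycarbonyl)cyclohexane-1-carboxylate, via mixed anhydride 23 (not isolated)
Conditions: 2,4,6-Cl3C6H2COCl, Et3N, THF, rt; then 22, DMAP, toluene, rt
Reagents that add atoms: none
Why: Yamaguchi esterification joins the two halves through the hindered secondary acid without touching the carbinol stereocentre.

Step 17
Reactants: 24 (1R)-2-chloro-1-[(5R)-5-ethynylcyclohex-1-en-1-yl]ethyl (1S,2R,3S)-2-(2-methoxy-2-oxoethyl)-3-(methoxycarbonyl)cyclohexane-1-carboxylate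
Product: 27 ring A 20-oic acid bearing at quaternary C-10 (CO2H α) the ring C unit with 9β-H and an (E)-8(15)-alkene carrying CH2Cl and a 13-[(trimethylsilyl)ethynyl] group (7- and 19-methyl esters; C-4 epimers), via silyl ketene acetal 25 (not isolated), via trimethylsilyl ester 26 (not isolated)
Conditions: LiN(iPr)2 (5 equiv), Me3SiCl (6 equiv), THF/DMPU, −78 °C → rt, then 60 °C; 1 M HCl
Reagents that add atoms: chlorotrimethylsilane C[Si](C)(C)Cl
Why: Ireland–Claisen rearrangement: all four acidic sites are silylated in situ and the allyl ester ketene acetal rearranges through a chair with CH2Cl equatorial, so the (R)-carbinol transfers its chirality to C-9 (H β) and gives the (E)-allylic chloride, while the C-5 side chain, forced axial by allylic strain from the two flanking ketene acetals, sends the new C9–C10 bond to the opposite face (C-9 trans to C-6).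

Step 18
Reactants: 27 the Claisen acid described in step 17
Product: 28 A/B/C tricyclic 20-oic acid with 8-vinyl and 13-[(trimethylsilyl)ethynyl] groups and 7- and 19-methyl esters (C-4 and C-6 epimer mixtures)
Conditions: KN(SiMe3)2 (2.1 equiv), THF, −78 → −20 °C
Reagents that add atoms: none
Why: Intramolecular SN2′ alkylation (5-exo): after the carboxylate, the only CH2 ester is deprotonated and its enolate attacks C-8 with loss of chloride; attack must come perpendicular to the exocyclic alkene from the side of the C-9 tether, so ring B is cis-fused to ring C (8-vinyl cis to 9-H) and C-8 becomes quaternary.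

Step 19
Reactants: 28 the tricyclic acid described in step 18
Product: 30 4β-methyl A/B/C tricyclic 20-oic acid with 8-vinyl and 13-ethynyl groups and 6β- and 4α-methyl esters, via methylated silylalkyne 29 (not isolated)
Conditions: LiN(iPr)2 (2.2 equiv), THF/DMPU, −78 → −40 °C; MeI, −78 °C; then NaOMe, MeOH, 55 °C
Reagents that add atoms: iodomethane CI
Why: Kinetic ester-enolate alkylation: the base removes the accessible C-4 proton and not the C-6 proton wedged between C-5 and quaternary C-8, MeI enters equatorially on the β face anti to the axial C-20 carboxylate (4β-Me, 4α-CO2Me), and methoxide then removes the alkynyl silyl group and equilibrates C-6 to the more stable 6β-ester.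

Step 20
Reactants: 30 the methylated tricyclic acid described in step 19
Product: 32 the corresponding 20-aldehyde (8-vinyl, 13-ethynyl, 7,19-dimethyl ester), via acid chloride 31 (not isolated)
Conditions: (COCl)2, cat. DMF, CH2Cl2, 0 °C; then LiAlH(OtBu)3, THF, −78 °C
Reagents that add atoms: none
Why: Acid chloride formation and chemoselective hydride reduction with LiAlH(OtBu)3 at −78 °C stop at the aldehyde and leave the methyl esters alone; C-10 is quaternary and cannot epimerise.

Step 21
Reactants: 32 the 20-aldehyde described in step 20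
Product: 34 15,20-dialdehyde (8-formyl, 13-ethynyl, 7,19-dimethyl ester), via vicinal diol 33 (not isolated)
Conditions: OsO4 (2 mol %), NaIO4, 2,6-lutidine, dioxane/H2O 3:1, rt
Reagents that add atoms: osmium tetroxide O=[Os](=O)(=O)=O; sodium periodate [Na+].[O-]I(=O)(=O)=O
Why: Lemieux–Johnson cleavage: OsO4 dihydroxylates the monosubstituted vinyl group much faster than the terminal alkyne and periodate cleaves the diol to the C-15 aldehyde.

Step 22
Reactants: 34 the 15,20-dialdehyde described in step 21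
Product: 35 tetracyclic 15β-triethylsilyloxy 7,19-dimethyl ester (the target as its dimethyl ester 15-O-triethylsilyl ether)
Conditions: Ni(cod)2 (15 mol %), PBu3 (30 mol %), Et3SiH, THF, rt
Reagents that add atoms: triethylsilane CC[SiH](CC)CC
Why: Nickel-catalysed reductive alkyne–aldehyde cyclisation (Montgomery): oxidative cyclisation of the C-15 aldehyde and the 1,3-diaxial alkyne on zerovalent nickel closes ring D, Et3SiH delivers H to C-17 and silicon to oxygen, and the aldehyde oxygen turns toward the C-9/C-11 side, away from the neighbouring 6β-ester, which gives the 15β-silyl ether.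

Step 23
Reactants: 35 tetracyclic 15β-triethylsilyloxy 7,19-dimethyl ester
Product: 37 the target gibberellin (15β-hydroxy 20-aldehyde 7,19-diacid), via silyl ether diacid 36 (not isolated)
Conditions: KOH, MeOH/H2O 3:1, 65 °C; then 1 M HCl to pH 2, THF, rt
Reagents that add atoms: potassium hydroxide [K+].[OH-]
Why: Saponification (the hindered axial C-19 ester is helped by the neighbouring C-20 aldehyde hydrate) followed by acid cleavage of the silyl ether; C-6 stays in its thermodynamic configuration, and the 15β-hydroxyl is poorly aligned with the C-7 carboxyl, so brief acidification at rt is not expected to lactonise it.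

**Compound list**

1 | methyl (2E)-but-2-enoate | C/C=C/C(=O)OC | starting material
2 | methyl (2E)-4-oxobut-2-enoate | O=C/C=C/C(=O)OC | intermediate
3 | (2E)-penta-2,4-dien-1-ol | OC/C=C/C=C | starting material
4 | tert-butyl(dimethyl)[(2E)-penta-2,4-dien-1-yloxy]silane | CC(C)(C)[Si](C)(C)OC/C=C/C=C | intermediate
5 | methyl (1S,2S,3S)-3-({[tert-butyl(dimethyl)silyl]oxy}methyl)-2-formylcyclohex-4-ene-1-carboxylate (CHO trans to CO2Me, cis to CH2OSi) | [C@H]1(CO[Si](C)(C)C(C)(C)C)C=CC[C@H](C(=O)OC)[C@H]1C=O | intermediate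
6 | methyl (1S,2R,3S)-3-({[tert-butyl(dimethyl)silyl]oxy}methyl)-2-(2-methoxyethenyl)cyclohex-4-ene-1-carboxylate (E/Z mixture) | [C@H]1(CO[Si](C)(C)C(C)(C)C)C=CC[C@H](C(=O)OC)[C@H]1C=COC | intermediate
7 | methyl (1S,2S,3S)-3-({[tert-butyl(dimethyl)silyl]oxy}methyl)-2-(2-methoxy-2-oxoethyl)cyclohex-4-ene-1-carboxylate | [C@H]1(CO[Si](C)(C)C(C)(C)C)C=CC[C@H](C(=O)OC)[C@H]1CC(=O)OC | intermediate
8 | methyl (1S,2S,3S)-3-({[tert-butyl(dimethyl)silyl]oxy}methyl)-2-(2-methoxy-2-oxoethyl)cyclohexane-1-carboxylate | [C@H]1(CO[Si](C)(C)C(C)(C)C)CCC[C@H](C(=O)OC)[C@H]1CC(=O)OC | intermediate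
9 | methyl (1S,2S,3S)-3-(hydroxymethyl)-2-(2-methoxy-2-oxoethyl)cyclohexane-1-carboxylate | OC[C@H]1CCC[C@H](C(=O)OC)[C@H]1CC(=O)OC | intermediate
10 | methyl (1S,2S,3S)-3-formyl-2-(2-methoxy-2-oxoethyl)cyclohexane-1-carboxylate | O=C[C@H]1CCC[C@H](C(=O)OC)[C@H]1CC(=O)OC | intermediate
11 | (1S,2S,3S)-2-(2-methoxy-2-oxoethyl)-3-(methoxycarbonyl)cyclohexane-1-carboxylic acid (ring A acid) | OC(=O)[C@H]1CCC[C@H](C(=O)OC)[C@H]1CC(=O)OC | intermediate
12 | methyl 2-(hydroxymethyl)prop-2-enoate | C=C(CO)C(=O)OC | starting material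
13 | methyl 2-(bromomethyl)prop-2-enoate | C=C(CBr)C(=O)OC | intermediate
14 | hex-5-enoyl chloride | C=CCCCC(=O)Cl | starting material
15 | (4S)-4-benzyl-3-(hex-5-enoyl)-1,3-oxazolidin-2-one | C=CCCCC(=O)N1[C@@H](Cc2ccccc2)COC1=O | intermediate
16 | (4S)-4-benzyl-3-{(2R)-2-[2-(methoxycarbonyl)prop-2-en-1-yl]hex-5-enoyl}-1,3-oxazolidin-2-one | C=CCC[C@H](CC(=C)C(=O)OC)C(=O)N1[C@@H](Cc2ccccc2)COC1=O | intermediate
17 | (4S)-4-benzyl-3-{[(1R)-3-(methoxycarbonyl)cyclohex-3-en-1-yl]carbonyl}-1,3-oxazolidin-2-one | O=C([C@@H]1CCC=C(C1)C(=O)OC)N1[C@@H](Cc2ccccc2)COC1=O | intermediate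
18 | methyl (5R)-5-(hydroxymethyl)cyclohex-1-ene-1-carboxylate | OC[C@@H]1CCC=C(C1)C(=O)OC | intermediate
19 | methyl (5R)-5-formylcyclohex-1-ene-1-carboxylate | O=C[C@@H]1CCC=C(C1)C(=O)OC | intermediate
20 | methyl (5R)-5-ethynylcyclohex-1-ene-1-carboxylate | C#C[C@@H]1CCC=C(C1)C(=O)OC | intermediate
21 | 2-chloro-1-[(5R)-5-ethynylcyclohex-1-en-1-yl]ethan-1-one | C#C[C@@H]1CCC=C(C1)C(=O)CCl | intermediate
22 | (1R)-2-chloro-1-[(5R)-5-ethynylcyclohex-1-en-1-yl]ethan-1-ol (ring C alcohol) | C#C[C@@H]1CCC=C(C1)[C@@H](O)CCl | intermediate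
23 | mixed anhydride of 11 with 2,4,6-trichlorobenzoic acid | O=C(OC(=O)c1c(Cl)cc(Cl)cc1Cl)[C@H]1CCC[C@H](C(=O)OC)[C@H]1CC(=O)OC | intermediate
24 | (1R)-2-chloro-1-[(5R)-5-ethynylcyclohex-1-en-1-yl]ethyl (1S,2R,3S)-2-(2-methoxy-2-oxoethyl)-3-(methoxycarbonyl)cyclohexane-1-carboxylate | C#C[C@@H]1CCC=C(C1)[C@@H](OC(=O)[C@H]2CCC[C@H](C(=O)OC)[C@H]2CC(=O)OC)CCl | intermediate
25 | tris(O-trimethylsilyl ketene acetal) of 24 with C-silylated alkyne (ketene acetal geometries undefined) | C[Si](C)(C)C#C[C@@H]1CCC=C(C1)[C@@H](OC(O[Si](C)(C)C)=C2CCCC(=C(OC)O[Si](C)(C)C)[C@H]2C=C(OC)O[Si](C)(C)C)CCl | intermediate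
26 | rearranged trimethylsilyl ester (C9–C10 bond made; C-4 and C-6 still silyl ketene acetals) | C[Si](C)(C)C#C[C@@H]1CC[C@@H]([C@]2(C(=O)O[Si](C)(C)C)CCCC(=C(OC)O[Si](C)(C)C)[C@H]2C=C(OC)O[Si](C)(C)C)/C(C1)=C/CCl | intermediate
27 | Claisen acid: 1-{(2E)-2-(2-chloroethylidene)-4-[(trimethylsilyl)ethynyl]cyclohexyl}-2-(2-methoxy-2-oxoethyl)-3-(methoxycarbonyl)cyclohexane-1-carboxylic acid; C-10 quaternary with CO2H α, 9β-H, C-4 epimers | C[Si](C)(C)C#C[C@@H]1CC[C@@H]([C@]2(C(=O)O)CCCC(C(=O)OC)[C@H]2CC(=O)OC)/C(C1)=C/CCl | intermediate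
28 | A/B/C tricyclic 20-oic acid, 8-vinyl, 13-[(trimethylsilyl)ethynyl], 7- and 19-methyl esters (C-4 and C-6 epimers) | C[Si](C)(C)C#C[C@@H]1CC[C@H]2[C@]3(C(=O)O)CCCC(C(=O)OC)[C@H]3C(C(=O)OC)[C@]2(C1)C=C | intermediate
29 | 4β-methyl derivative of 28 (4α-CO2Me; C-6 epimers) | C[Si](C)(C)C#C[C@@H]1CC[C@H]2[C@]3(C(=O)O)CCC[C@@](C)(C(=O)OC)[C@H]3C(C(=O)OC)[C@]2(C1)C=C | intermediate
30 | 4β-methyl-8-vinyl-13-ethynyl A/B/C tricyclic 20-oic acid 7,19-dimethyl ester (6β-CO2Me) | C#C[C@@H]1CC[C@H]2[C@]3(C(=O)O)CCC[C@@](C)(C(=O)OC)[C@H]3[C@H](C(=O)OC)[C@]2(C1)C=C | intermediate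
31 | acid chloride of 30 | C#C[C@@H]1CC[C@H]2[C@]3(C(=O)Cl)CCC[C@@](C)(C(=O)OC)[C@H]3[C@H](C(=O)OC)[C@]2(C1)C=C | intermediate
32 | 20-aldehyde corresponding to 30 | C#C[C@@H]1CC[C@H]2[C@]3(C=O)CCC[C@@](C)(C(=O)OC)[C@H]3[C@H](C(=O)OC)[C@]2(C1)C=C | intermediate
33 | diol from dihydroxylation of the 8-vinyl group of 32 (carbinol configuration undefined) | C#C[C@@H]1CC[C@H]2[C@]3(C=O)CCC[C@@](C)(C(=O)OC)[C@H]3[C@H](C(=O)OC)[C@]2(C1)C(O)CO | intermediate
34 | 15,20-dialdehyde (8-formyl, 13-ethynyl, 7,19-dimethyl ester) | C#C[C@@H]1CC[C@H]2[C@]3(C=O)CCC[C@@](C)(C(=O)OC)[C@H]3[C@H](C(=O)OC)[C@]2(C1)C=O | intermediate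
35 | tetracyclic 15β-triethylsilyloxy 7,19-dimethyl ester: the target as its dimethyl ester 15-O-triethylsilyl ether (16-methylene, 20-aldehyde) | C=C1[C@@H]2CC[C@H]3[C@]4(C=O)CCC[C@@](C)(C(=O)OC)[C@H]4[C@H](C(=O)OC)[C@]3(C2)[C@@H]1O[Si](CC)(CC)CC | intermediate
36 | silyl ether diacid: the target as its 15-O-triethylsilyl ether (formed as its dipotassium salt) | C=C1[C@@H]2CC[C@H]3[C@]4(C=O)CCC[C@@](C)(C(=O)O)[C@H]4[C@H](C(=O)O)[C@]3(C2)[C@@H]1O[Si](CC)(CC)CC | intermediate
37 | the target gibberellin: 15β-hydroxy-16-methylene 20-aldehyde 7,19-dicarboxylic acid of the gibberellane skeleton (4β-Me, 4α-CO2H, 5β-H, 6β-CO2H, 9β-H, 10α-CHO) | C=C1[C@@H]2CC[C@H]3[C@]4(C=O)CCC[C@@](C)(C(=O)O)[C@H]4[C@H](C(=O)O)[C@]3(C2)[C@@H]1O | target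

**Step count and risks**

Total step count: 23. Longest linear sequence: 15 steps (14 → 15 → 16 → 17 → 18 → 20 → 21 → 22 → 24 → 27 → 28 → 30 → 32 → 34 → 35 → 37; the branch from 12 is equally long, the ring A branch is 14).

Step 17 (Ireland–Claisen) is the most likely to fail: the hindered tertiary C-10 proton must be removed beside three other acidic sites, and the face selectivity at C-10 rests on a conformational argument. The fallback sets out from silyl ether 8 and alcohol 22 and comes back at acid 27; it uses an aliphatic Claisen rearrangement at the aldehyde oxidation level, with no enolate. Alcohol 22 is C-silylated (EtMgBr, Me3SiCl, THF; dilute citric acid) to (1R)-2-chloro-1-{(5R)-5-[(trimethylsilyl)ethynyl]cyclohex-1-en-1-yl}ethan-1-ol F1. Silyl ether 8 is cleaved with HF·pyridine and the alcohol (9 of the list), used at once, is oxidised with Dess–Martin periodinane to aldehyde 10, here isolated, which HC(OMe)3 and pyridinium p-toluenesulfonate turn into the dimethyl acetal F2. Heating F2 with F1 and catalytic propionic acid in xylene at 140 °C while MeOH distils gives, by acetal exchange and loss of MeOH, the allyl enol ether F3 (not isolated), which rearranges with the same chirality transfer to the α-quaternary aldehyde F4. Pinnick oxidation (NaClO2, NaH2PO4, 2-methylbut-2-ene) of F4 gives 27.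

Step 18 (SN2′ closure of ring B) may fail because it builds a quaternary centre flanked by two substituted carbons, and the carboxylate could compete as an oxygen nucleophile. The fallback sets out from 27 and comes back at 28. The ester is converted into its zinc enolate (LiN(SiMe3)2 2.1 equiv, then ZnCl2) and the allylic chloride is ionised with Pd2(dba)3 (2.5 mol %) and dppe in THF at 40 °C. Ring closure then runs as a Tsuji–Trost alkylation through a π-allyl complex of divalent palladium, with attack at the allyl terminus that closes the five-membered ring, in place of the uncatalysed displacement. It creates no new compound (none, F0).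

Step 22 (nickel-catalysed cyclisation) may fail because terminal alkynes can oligomerise on zerovalent nickel and the 15-configuration depends on the orientation of the aldehyde. The fallback sets out from 34 and comes back at 37. Markovnikov hydroiodination of the alkyne (NaI, Me3SiCl, H2O, MeCN, 0 °C) gives the 2-iodoalkene F5. Nozaki–Hiyama–Kishi cyclisation (CrCl2 4 equiv, NiCl2 1 mol %, DMF, rt), in which the vinyl species of trivalent chromium adds to the C-15 aldehyde, gives the free 15β-hydroxy 7,19-dimethyl ester F6. Saponification as in step 23 (KOH, MeOH/H2O, 65 °C; acidify) gives 37.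

**Further compounds**

F1 | step 17 | (1R)-2-chloro-1-{(5R)-5-[(trimethylsilyl)ethynyl]cyclohex-1-en-1-yl}ethan-1-ol | C[Si](C)(C)C#C[C@@H]1CCC=C(C1)[C@@H](O)CCl
F2 | step 17 | methyl (1S,2S,3S)-3-(dimethoxymethyl)-2-(2-methoxy-2-oxoethyl)cyclohexane-1-carboxylate | COC(OC)[C@H]1CCC[C@H](C(=O)OC)[C@H]1CC(=O)OC
F3 | step 17 | allyl enol ether from F2 and F1 (enol ether geometry undefined) | C[Si](C)(C)C#C[C@@H]1CCC=C(C1)[C@@H](OC=C2CCC[C@H](C(=O)OC)[C@H]2CC(=O)OC)CCl
F4 | step 17 | 20-aldehyde analogue of 27 (C-10 quaternary, CHO α, 9β-H, (E)-allylic chloride, silylalkyne) | C[Si](C)(C)C#C[C@@H]1CC[C@@H]([C@]2(C=O)CCC[C@H](C(=O)OC)[C@H]2CC(=O)OC)/C(C1)=C/CCl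
F0 | step 18 | none | none
F5 | step 22 | 13-(1-iodoethenyl) analogue of dialdehyde 34 | C=C(I)[C@@H]1CC[C@H]2[C@]3(C=O)CCC[C@@](C)(C(=O)OC)[C@H]3[C@H](C(=O)OC)[C@]2(C1)C=O
F6 | step 22 | free 15β-hydroxy 7,19-dimethyl ester of the target (the alcohol corresponding to silyl ether 35) | C=C1[C@@H]2CC[C@H]3[C@]4(C=O)CCC[C@@](C)(C(=O)OC)[C@H]4[C@H](C(=O)OC)[C@]3(C2)[C@@H]1O
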